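**Plan**

1. Cuts, backwards: the phenol O–CH3 bond; C3–C3a of ring A, which leaves a terminal ynone on the carbon ortho to OMe; the aryl–C(=O) bond of that ynone (aryl iodide, CO, alkyne); the aryl–C(OH) bond of ring D; the two ketal C–O bonds; ring E back to maleic anhydride and an aroyl ylide.
2. Feature that permits the last ring closure: ring A (carbonyl C1, C2, C3) spans the two peri carbons C9a and C3a of a naphthalene that bears oxygen on C9. C1 therefore sits ortho to that oxygen and C3 on the peri carbon, which the oxygen activates through the ring system.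
3. Forward order: rings B/C (naphthalene from the tetralone) → ring E (2-aroylcyclopent-4-ene-1,3-dione) → spiro naphthodioxine → ring D (ketone arylation) → iodide, ynone → ring A → free phenol.
4. Stereochemistry: dione 14 is achiral. A chiral palladium catalyst arylates one of its two enantiotopic carbonyls and fixes the carbinol carbon (R). The adjacent methine (S) follows because rings D and E can only be cis-fused. The tertiary alcohol is carried unprotected and no later step touches either centre.
5. Ring letters: A enone ring; B and C benzenoid rings of the phenalenone; D five-membered ring holding the ketal and carbinol carbons; E cyclopentenone.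

Key step: step 12

Assumption: the sense of asymmetric induction in step 8 cannot be derived with confidence from the ligand structure; whichever ligand enantiomer delivers 15 as drawn is used, the first run showing which that is.

Step 1
Reactants: 1 6-methoxy-2-tetralone
Product: 2 2-bromo-6-methoxy-3,4-dihydronaphthalene-1-carbaldehyde
Conditions: PBr3, DMF, CHCl3, 0 °C to 60 °C; aq NaOAc
Reagents that add atoms: phosphorus tribromide, BrP(Br)Br; N,N-dimethylformamide, CN(C)C=O; water, O
Why: Vilsmeier–Haack–Arnold bromoformylation: the bromoiminium salt from DMF and PBr3 formylates the enol of the 2-tetralone at the benzylic C1 and exchanges the enol oxygen for bromide, the usual course for 2-tetralones, and aqueous work-up frees the aldehyde.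

Step 2
Reactants: 2 2-bromo-6-methoxy-3,4-dihydronaphthalene-1-carbaldehyde
Product: 3 2-bromo-6-methoxynaphthalene-1-carbaldehyde
Conditions: DDQ, toluene, 90 °C
Reagents that add atoms: none
Why: DDQ dehydrogenation (hydride abstraction, then loss of a proton) aromatises the 3,4-dihydronaphthalene, driven by the gain of the second benzenoid ring, without touching aldehyde, bromide or methyl ether.

Step 3
Reactants: 3 2-bromo-6-methoxynaphthalene-1-carbaldehyde
Product: 4 2-bromo-6-methoxynaphthalene-1-carboxylic acid
Conditions: NaClO2, NaH2PO4, 2-methyl-2-butene, t-BuOH/H2O, rt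
Reagents that add atoms: sodium chlorite, [Na+].[O-]Cl=O
Why: Pinnick oxidation: chlorous acid oxidises the hindered aryl aldehyde to the acid, and 2-methyl-2-butene takes up the hypochlorous acid that would otherwise chlorinate the methoxynaphthalene.

Step 4
Reactants: 4 2-bromo-6-methoxynaphthalene-1-carboxylic acid
Product: 6 1-(2-bromo-6-methoxynaphthalen-1-yl)-2-(triphenyl-λ5-phosphanylidene)ethan-1-one, via acid chloride 5 (not isolated)
Conditions: (COCl)2, DMF (cat.), CH2Cl2, 0 °C to rt; then Ph3P=CH2 (2.1 equiv, from Ph3PCH3Br and NaN(SiMe3)2), THF, −78 °C to rt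
Reagents that add atoms: oxalyl chloride, O=C(Cl)C(=O)Cl (chlorine of 5 only); methylenetriphenylphosphorane, C=P(c1ccccc1)(c1ccccc1)c1ccccc1 (made in the flask from methyltriphenylphosphonium bromide, C[P+](c1ccccc1)(c1ccccc1)c1ccccc1.[Br-])
Why: Acid chloride formation followed by C-acylation of a phosphorus ylide, in which the second equivalent of ylide deprotonates the acylphosphonium salt to the stabilised aroyl ylide.

Step 5
Reactants: 6 aroyl ylide; 7 maleic anhydride
Product: 8 (5E)-5-[2-(2-bromo-6-methoxynaphthalen-1-yl)-2-oxoethylidene]furan-2(5H)-one
Conditions: toluene, 60 °C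
Reagents that add atoms: none
Why: Wittig olefination of an anhydride carbonyl by a stabilised ylide, the established entry to 4-ylidenebutenolides from maleic anhydride; the alkene geometry is of no consequence because it is lost in step 6.

Step 6
Reactants: 8 ylidenebutenolide
Product: 10 2-[(2-bromo-6-methoxynaphthalen-1-yl)(hydroxy)methylidene]cyclopent-4-ene-1,3-dione, via keto ester 9 (not isolated)
Conditions: NaOMe, MeOH, 0 °C to rt; then aq HCl
Reagents that add atoms: sodium methoxide, [Na+].[O-]C (methoxy group of 9 only)
Why: Ylidenebutenolide-to-cyclopentenedione rearrangement: methoxide opens the enol lactone to the (Z)-keto ester 9, whose 1,3-diketone carbanion closes onto the ester in a Claisen (Dieckmann-type) condensation, and the vinylogous acid, enolised outside the ring because an enol inside it would be a cyclopentadienone, is the sink.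

Step 7
Reactants: 10 2-aroylcyclopentenedione (exocyclic enol); 11 1,8-dihydroxynaphthalene
Product: 14 2-[2-(2-bromo-6-methoxynaphthalen-1-yl)naphtho[1,8-de][1,3]dioxin-2-yl]cyclopent-4-ene-1,3-dione, via vinylogous acid chloride 12 (not isolated), via aryl enol ether 13 (not isolated)
Conditions: (COCl)2, DMF (cat.), CH2Cl2, 0 °C; then 11, i-Pr2NEt, MeCN, 0 °C to rt; pH 4 buffer
Reagents that add atoms: oxalyl chloride, O=C(Cl)C(=O)Cl (chlorine of 12 only)
Why: Vilsmeier-type exchange of the exocyclic enol hydroxyl for chloride, then double conjugate addition of the peri-diol at that one carbon (addition–elimination by the first naphthoxide, 6-exo-trig oxa-Michael closure by the second, as dithiols and catechols do with ynones and β-halo enones); under base the closed ketal is favoured because its dione anion is a weaker base than a naphthoxide, and buffered work-up protonates it on carbon.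

Step 8
Reactants: 14 spiroketal dione
Product: 15 core alcohol (cis-fused rings D/E; carbinol R, methine S)
Conditions: Pd(OAc)2 (10 mol%), DTBM-SEGPHOS (12 mol%, enantiomer chosen for the configuration of 15), KOAc, i-PrOH, toluene, 80 °C
Reagents that add atoms: none
Why: Enantioselective palladium-catalysed intramolecular addition of an aryl bromide to a ketone, run as a desymmetrisation of a cyclic 1,3-diketone: oxidative addition gives an arylpalladium bromide that the two-atom tether holds over ring E, the chiral bisphosphine selects one of the two enantiotopic carbonyls for 1,2-insertion and so sets the carbinol carbon, the methine follows because the new five-membered ring can only be cis-fused, i-PrOH returns the catalyst to zerovalent palladium, and acetate is too weak a base to deprotonate the dione, which is wholly ketonic because its enol would be a cyclopentadienone.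

Step 9
Reactants: 15 core alcohol
Product: 16 1-iodo derivative of 15 (iodine on naphthalene C1, ortho to OMe)
Conditions: N-iodosuccinimide (1.05 equiv), CF3CO2H (10 mol%), MeCN, −20 °C to 0 °C
Reagents that add atoms: N-iodosuccinimide, O=C1CCC(=O)N1I
Why: Electrophilic aromatic iodination: C1 of a 2-methoxynaphthalene, α and ortho to the methoxy group, is the most nucleophilic arene position in 15, more so than the naphthodioxine ring whose ketal oxygens are weaker donors, and one equivalent of reagent at low temperature is used to keep to that site.

Step 10
Reactants: 16 aryl iodide; 17 ethynyltrimethylsilane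
Product: 18 silyl ynone (C(=O)C≡C–SiMe3 on naphthalene C1)
Conditions: CO (1 atm), PdCl2(PPh3)2 (5 mol%), CuI (2 mol%), Et3N, THF, rt
Reagents that add atoms: carbon monoxide, [C-]#[O+]
Why: Carbonylative Sonogashira coupling: oxidative addition of the aryl iodide, CO insertion to the aroylpalladium species and capture by the copper acetylide give the ynone at room temperature, conditions that leave enone, ketal and free tertiary alcohol alone.

Step 11
Reactants: 18 silyl ynone
Product: 19 terminal ynone (prop-2-ynoyl group on naphthalene C1)
Conditions: Na2B4O7·10H2O (0.2 equiv), MeOH/THF/H2O, 0 °C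
Reagents that add atoms: none
Why: Base-catalysed protodesilylation of an alkynylsilane (methanolysis of the C–Si bond), which with the weak borate base stops before methanol adds to the electron-poor triple bond.

Step 12
Reactants: 19 terminal ynone
Product: 20 spiropreussione B methyl ether
Conditions: Ph3PAuNTf2 (5 mol%), ClCH2CH2Cl, 50 °C
Reagents that add atoms: none
Why: Ph3PAuNTf2 (monovalent gold with a non-nucleophilic counter-ion) binds the alkyne of the ynone; the peri carbon C8 of the naphthalene, conjugated with the C2 methoxy group and held next to the alkyne terminus once the aroyl group turns into the ring plane, attacks the terminal carbon in a Friedel–Crafts sense, and rearomatisation followed by protodeauration releases the enone. The closest known reaction type is the gold- or acid-promoted intramolecular hydroarylation of aryl ynones and aryl propiolates (a Friedel–Crafts conjugate addition), closure onto a naphthalene peri carbon being its less common variant. Ring A closes in the 6-endo-dig mode by forming the C3–C3a bond, which gives the phenalenone at the right oxidation level without a separate oxidation. No stereocentre is formed, and the two existing ones are remote and cannot epimerise to a trans-fused isomer. The step needs attack at the alkyne terminus, not at the internal carbon (5-exo) or by the methoxy oxygen: conjugation with the carbonyl makes the terminus the electrophilic carbon, the 5-exo product would be a strained peri-fused five-membered ring, and oxygen attack is reversible because the triflimide counter-ion cannot remove the methyl group. The hydroxy enone, the diaryl ketal and the tertiary alcohol are inert to this nearly neutral catalyst.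

Step 13
Reactants: 20 spiropreussione B methyl ether
Product: 21 spiropreussione B
Conditions: BCl3 (3 equiv), CH2Cl2, −78 °C to 0 °C; aq NaHCO3
Reagents that add atoms: none
Why: Chelation-assisted Lewis acid demethylation: BCl3 binds the phenalenone carbonyl and the peri methoxy oxygen in a six-membered chelate and chloride removes the methyl group at low temperature, while the diaryl ketal persists and the tertiary alcohol, whose ionisation would give an antiaromatic oxocyclopentenyl cation, is merely held as a borate until work-up.

**Compound list**

1 | 6-methoxy-2-tetralone | COc1ccc2c(c1)CCC(=O)C2 | starting material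
2 | 2-bromo-6-methoxy-3,4-dihydronaphthalene-1-carbaldehyde | COc1ccc2c(c1)CCC(Br)=C2C=O | intermediate
3 | 2-bromo-6-methoxynaphthalene-1-carbaldehyde | COc1ccc2c(c1)ccc(Br)c2C=O | intermediate
4 | 2-bromo-6-methoxynaphthalene-1-carboxylic acid | COc1ccc2c(c1)ccc(Br)c2C(=O)O | intermediate
5 | 2-bromo-6-methoxynaphthalene-1-carbonyl chloride (not isolated) | COc1ccc2c(c1)ccc(Br)c2C(=O)Cl | intermediate
6 | 1-(2-bromo-6-methoxynaphthalen-1-yl)-2-(triphenyl-λ5-phosphanylidene)ethan-1-one (aroyl ylide) | COc1ccc2c(c1)ccc(Br)c2C(=O)C=P(c1ccccc1)(c1ccccc1)c1ccccc1 | intermediate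
7 | maleic anhydride | O=C1OC(=O)C=C1 | starting material
8 | (5E)-5-[2-(2-bromo-6-methoxynaphthalen-1-yl)-2-oxoethylidene]furan-2(5H)-one | COc1ccc2c(c1)ccc(Br)c2C(=O)/C=C1/OC(=O)C=C1 | intermediate
9 | methyl (2Z)-6-(2-bromo-6-methoxynaphthalen-1-yl)-4,6-dioxohex-2-enoate (not isolated) | COC(=O)/C=C\C(=O)CC(=O)c1c(Br)ccc2cc(OC)ccc12 | intermediate
10 | 2-[(2-bromo-6-methoxynaphthalen-1-yl)(hydroxy)methylidene]cyclopent-4-ene-1,3-dione | COc1ccc2c(c1)ccc(Br)c2C(O)=C1C(=O)C=CC1=O | intermediate
11 | 1,8-dihydroxynaphthalene | Oc1cccc2cccc(O)c12 | starting material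
12 | 2-[(2-bromo-6-methoxynaphthalen-1-yl)chloromethylidene]cyclopent-4-ene-1,3-dione (not isolated) | COc1ccc2c(c1)ccc(Br)c2C(Cl)=C1C(=O)C=CC1=O | intermediate
13 | 2-{(2-bromo-6-methoxynaphthalen-1-yl)[(8-hydroxynaphthalen-1-yl)oxy]methylidene}cyclopent-4-ene-1,3-dione (not isolated) | COc1ccc2c(c1)ccc(Br)c2C(Oc1cccc2cccc(O)c12)=C1C(=O)C=CC1=O | intermediate
14 | 2-[2-(2-bromo-6-methoxynaphthalen-1-yl)naphtho[1,8-de][1,3]dioxin-2-yl]cyclopent-4-ene-1,3-dione (achiral) | COc1ccc2c(c1)ccc(Br)c2C1(Oc2cccc3cccc(c23)O1)C1C(=O)C=CC1=O | intermediate
15 | core alcohol: 2-methoxynaphthalene whose C5 bears the spiro naphtho[1,8-de][1,3]dioxine ketal carbon and whose C6 bears the tertiary carbinol carbon (R, OH); ketal carbon, methine (S) and carbinol carbon close ring D with C5–C6; methine–C(=O)–CH=CH–carbinol closes cyclopentenone ring E; rings D and E cis-fused | COc1ccc2c(c1)ccc3c2C1(Oc2cccc4cccc(c24)O1)[C@@H]1C(=O)C=C[C@]31O | intermediate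
16 | 15 with iodine on naphthalene C1 (ortho to OMe); carbinol R, methine S | COc1ccc2c(c1I)ccc3c2C1(Oc2cccc4cccc(c24)O1)[C@@H]1C(=O)C=C[C@]31O | intermediate
17 | ethynyltrimethylsilane | C#C[Si](C)(C)C | starting material
18 | 15 with a 3-(trimethylsilyl)prop-2-ynoyl group on naphthalene C1; carbinol R, methine S | COc1ccc2c(c1C(=O)C#C[Si](C)(C)C)ccc3c2C1(Oc2cccc4cccc(c24)O1)[C@@H]1C(=O)C=C[C@]31O | intermediate
19 | 15 with a prop-2-ynoyl group on naphthalene C1 (terminal ynone); carbinol R, methine S | COc1ccc2c(c1C(=O)C#C)ccc3c2C1(Oc2cccc4cccc(c24)O1)[C@@H]1C(=O)C=C[C@]31O | intermediate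
20 | spiropreussione B methyl ether (9-methoxyphenalenone; carbinol R, methine S) | O=C1C=Cc2cc3c(c4ccc(OC)c1c24)C1(Oc2cccc4cccc(c24)O1)[C@@H]1C(=O)C=C[C@]31O | intermediate
21 | spiropreussione B (carbinol R, methine S) | O=C1C=Cc2cc3c(c4ccc(O)c1c24)C1(Oc2cccc4cccc(c24)O1)[C@@H]1C(=O)C=C[C@]31O | target

**Step count and risks**

Total: 13 steps. Longest linear sequence: 13 steps (1 to 21).

1. Step 8 (ring D closure and both stereocentres). What may go wrong: loss of bromine by protonolysis of the arylpalladium intermediate through the acidic dione C–H, base-induced opening of the ketal by retro-oxa-Michael reaction, consumption of the enedione double bond by hydride or Heck pathways, or poor discrimination between the two carbonyls. The fallback sets out from 3 and comes back at 15. It closes ring D first, on a carbonyl that is not part of an acidic dione, sets the methine with an auxiliary, and then closes ring E. Ohira–Bestmann alkynylation of 3 (dimethyl (1-diazo-2-oxopropyl)phosphonate, K2CO3, MeOH) should give 2-bromo-1-ethynyl-6-methoxynaphthalene F1. LiN(SiMe3)2 and ClCO2Me should give methyl 3-(2-bromo-6-methoxynaphthalen-1-yl)prop-2-ynoate F2. Double oxa-Michael addition of 11 (Cs2CO3, MeCN) should give the ketal ester F3. Bromine–lithium exchange with t-BuLi (THF, −100 °C) and Parham cycliacylation should give the spiro ketal indanone F4, in which ring D is closed. Condensation with (R)-1-amino-2-(methoxymethyl)pyrrolidine should give the RAMP hydrazone F5. LiN(i-Pr)2 and then (Z)-3-bromo-1-iodoprop-1-ene (two steps from ethyl (Z)-3-iodoacrylate with i-Bu2AlH and CBr4/PPh3) should give the alkylated hydrazone F6; this SAMP/RAMP hydrazone alkylation sets the methine, the (R)-auxiliary being chosen by the established model for cyclic ketones. Aqueous oxalic acid should free the ketone F7. CrCl2 with catalytic NiCl2 in DMF (Nozaki–Hiyama–Kishi reaction) should add the (Z)-vinyl iodide to the ring D ketone and close ring E as the cis-fused tertiary allylic alcohol F8. SeO2/t-BuOOH should oxidise the one allylic CH2 to the allylic diol F9, and Dess–Martin periodinane should oxidise its secondary hydroxyl to give 15.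

2. Step 7 (spiroketal). What may go wrong: the ring-closing second addition stalls at the open enol ether, C-alkylation of the naphthol competes with O-attack, or the ketal reopens when the dione anion is protonated. The fallback sets out from 10 and comes back at 14. It replaces the chloride/base sequence by an acid-catalysed, thermodynamically driven trans-ketalisation. O-Methylation of the vinylogous acid with Me3SiCHN2 (MeOH/toluene) should give the methyl enol ether 2-[(2-bromo-6-methoxynaphthalen-1-yl)(methoxy)methylidene]cyclopent-4-ene-1,3-dione F10. This is heated with 11 and catalytic TsOH in toluene while methanol is distilled out. Exchange of the alkoxy group of a vinylogous ester and acid-catalysed ketalisation with 1,8-dihydroxynaphthalene are both known operations.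

3. Step 12 (ring A). What may go wrong: cyclisation through the methoxy oxygen with loss of the methyl group, hydration of the ynone, or no turnover because the flanked aroyl group stays twisted out of the ring plane. The fallback sets out from 19 and comes back at 20. It makes the same C3–C3a bond by palladium-catalysed C–H alkenylation instead of π-acid activation. NaI in AcOH should add HI across the ynone to give the (Z)-β-iodoenone F11. Pd(OAc)2, PCy3·HBF4, pivalic acid and K2CO3 in DMA at 100 °C (intramolecular direct arylation-type C–H functionalisation forming a six-membered ring) should then close ring A at the peri C–H with loss of HI.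

**Further compounds**

F1 | step 8 | 2-bromo-1-ethynyl-6-methoxynaphthalene | COc1ccc2c(c1)ccc(Br)c2C#C
F2 | step 8 | methyl 3-(2-bromo-6-methoxynaphthalen-1-yl)prop-2-ynoate | COC(=O)C#Cc1c(Br)ccc2cc(OC)ccc12
F3 | step 8 | methyl [2-(2-bromo-6-methoxynaphthalen-1-yl)naphtho[1,8-de][1,3]dioxin-2-yl]acetate | COC(=O)CC1(Oc2cccc3cccc(c23)O1)c1c(Br)ccc2cc(OC)ccc12
F4 | step 8 | 7-methoxyspiro[cyclopenta[a]naphthalene-1,2'-naphtho[1,8-de][1,3]dioxin]-3(2H)-one | COc1ccc2c(c1)ccc3c2C1(Oc2cccc4cccc(c24)O1)CC3=O
F5 | step 8 | hydrazone of F4 with (R)-1-amino-2-(methoxymethyl)pyrrolidine | COc1ccc2c(c1)ccc3c2C1(Oc2cccc4cccc(c24)O1)CC3=NN1CCC[C@@H]1COC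
F6 | step 8 | hydrazone F5 bearing a (2Z)-3-iodoprop-2-en-1-yl group on C2 (2R) | COc1ccc2c(c1)ccc3c2C1(Oc2cccc4cccc(c24)O1)[C@H](C/C=C\I)C3=NN1CCC[C@@H]1COC
F7 | step 8 | (2R)-2-[(2Z)-3-iodoprop-2-en-1-yl]-7-methoxyspiro[cyclopenta[a]naphthalene-1,2'-naphtho[1,8-de][1,3]dioxin]-3(2H)-one | COc1ccc2c(c1)ccc3c2C1(Oc2cccc4cccc(c24)O1)[C@H](C/C=C\I)C3=O
F8 | step 8 | cis-fused tertiary allylic alcohol (15 with CH2 in place of the ring E carbonyl) | COc1ccc2c(c1)ccc3c2C1(Oc2cccc4cccc(c24)O1)[C@@H]1CC=C[C@]31O
F9 | step 8 | allylic diol (15 with CH(OH) in place of the ring E carbonyl; both epimers at that carbon) | COc1ccc2c(c1)ccc3c2C1(Oc2cccc4cccc(c24)O1)[C@@H]1C(O)C=C[C@]31O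
F10 | step 7 | 2-[(2-bromo-6-methoxynaphthalen-1-yl)(methoxy)methylidene]cyclopent-4-ene-1,3-dione | COc1ccc2c(c1)ccc(Br)c2C(OC)=C1C(=O)C=CC1=O
F11 | step 12 | (Z)-β-iodoenone: 15 with a (2Z)-3-iodoprop-2-enoyl group on naphthalene C1 | COc1ccc2c(c1C(=O)/C=C\I)ccc3c2C1(Oc2cccc4cccc(c24)O1)[C@@H]1C(=O)C=C[C@]31O
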